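## Analysis of the target

The target is a 36-membered macrolactone: C1 (ester carbonyl) through C35 and the ring oxygen form the ring, and C35 carries a hexan-2-yl side chain (C36 with its methyl, then C37–C40). The only unsaturation is the (2Z)-3-methyl enoate C1–C3, in which the C4 ring methylene is cis to the carbonyl and the methyl is trans. Nine free secondary hydroxyls sit at C7, C9, C13, C17, C21, C25, C27, C29 and C33. With C35 and C36 they make eleven stereocentres (7S, 9R, 13S, 17R, 21R, 25S, 27S, 29S, 33R, 35R, 36S). Drawn as a zigzag, C7/C9, C25/C27 and C33/C35 are syn-1,3 pairs, C27/C29 is anti-1,3 and C35/C36 is anti. C13, C17 and C21 are isolated carbinols, each three methylenes away from its neighbours, so five 1,5-relationships cannot be set by induction from a neighbouring centre. Sensitive points are the Z-enoate (geometry, conjugate addition), the lactone (it can migrate to O33 once the hydroxyls are free), and the need to keep O35 distinct from nine similar oxygens. The strategy rests on C1–C3: C1–C2 is a malonate-derived acetate unit bound through O35, and C3 is an acyl carbon whose methyl is a branch on a former ketone. The ring can therefore be closed by forming C2–C3 as a β-keto lactone, with the methyl added afterwards.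

## Retrosynthetic reasoning

**Protecting groups and C3–CH3.** Target 53 is first simplified at the periphery. The seven silyl ethers and the acetonide of 52 come off last, so no free polyol is carried through C–C bond formation. In 52 the C3–CH3 bond is cut, leading to the (E)-enol triflate 51 and from there to the β-keto lactone 50. The cut is placed here and not at C2=C3 because an olefination would have to tell a methyl from a long alkyl chain at C3. The enol sulfonate geometry of a β-keto ester, by contrast, can be chosen through the counter-ion and is then transferred with retention by a metal-catalysed methyl coupling. The forward steps must put the sulfonate oxygen trans to C1 and leave the lactone alone.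

**C2–C3 and the ring.** In 50 the C2–C3 bond is cut. This opens the ring to the seco compound 48, in which C3 is an S-phenyl thioester and O35 carries a malonic half-ester. It is the bond a chain-building enzyme would make last. Cutting it removes the ring and one skeletal bond together, and the ester bond O35–C1, the usual site of macrolactonisation, can be made on an open chain without dilution. The forward reaction has to make the malonate α-carbon attack a remote thioester within one molecule and then decarboxylate.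

**O35–C1 and C3–S.** 48 is cut at O35–C1 to alcohol 46 and the dioxanedione 47. 46 is traced through its O35 benzyl-type ether 45 and cut at C3–S to acid 43 and thiophenol 44. The ester comes from thermal opening of 47, which needs no activating agent and leaves the thioester alone. O35 is the only oxygen held as an oxidatively cleavable ether, which singles it out.

**C10–C11.** The chain of 43 is cut at C10–C11 into the C11–C40 bromide 39 and the C3–C10 epoxide 8. Opening an epoxide at its CH2 terminus forms the bond and delivers the C9 hydroxyl without touching a stereocentre. The carboxyl end can ride in as a tert-butyl ester on the electrophile, so it never has to survive the making of an organomagnesium reagent.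

**C22–C23, C18–C19 and C14–C15.** 39 is cut three times in the same way, releasing three copies of the C4 epoxide 2 and the C23–C40 chloride 30. C13, C17 and C21 have the same sense and the same four-carbon repeat, so one enantiopure building block serves for all three. Each configuration is bought with the epoxide rather than induced, which is the reliable option for 1,5-related centres. Forward, each cycle is a copper-catalysed Grignard opening followed by silylation, and the primary bromide left by 2 is the next nucleophile.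

**C32–C33 and the C33 carbinol.** The C33 hydroxyl of 30 is traced back to ketone 28, the ketone to dithioketal 27, and 27 is cut at C32–C33 into the C33–C40 dithiane 17 and the C23–C32 iodide 25. Here the acyl-anion carbon becomes a carbinol of the target, so nothing has to be removed reductively. The O35 ether, 1,3 to the ketone, can steer the hydride to the syn product.

**C29–C30.** 25 is cut at C29–C30 to aldehyde 21 and an allyl unit. 21 is traced through 20 and 19 to the purchasable acetonide 18, whose stereocentres are C25 and C27 and whose ester and nitrile carbons are C23 and C29. One reagent-controlled allyl transfer sets C29 anti to C27, and the allyl terminus becomes the C32 iodide.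

**C33–C34 and C36–CH3.** 17 is cut at C33–C34 to 1,3-dithiane 14 and epoxide 13. 13 is traced through diol 11 to epoxy alcohol 10 and (E)-hept-2-en-1-ol 9. The C36–methyl bond is cut on the understanding that methyl enters anti to the epoxide oxygen, so one asymmetric epoxidation fixes both C35 and C36.

**West epoxide.** 8 is traced through 7 and the cyclic iodocarbonate 6 to homoallylic alcohol 4, which is cut at C7–C8 to aldehyde 3 and an allyl unit. C7 is set by reagent control and C9 by 1,3-induction through a six-membered carbonate.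

**C4 unit.** 2 is traced to its racemate 1 by hydrolytic kinetic resolution.

## Alternatives that were turned down

**Alternative 1:** The disconnection is at C8–C9 and C13–C14, taking the C2-related pair C9/C13 out as one unit.
- **Key step:** pentane-1,5-diol A1 is dehydrogenated at each end in turn by a cyclometalated iridium catalyst and each transient aldehyde is allylated, which should give (4R,8R)-undeca-1,10-diene-4,8-diol A2.
- **For it:** two C–C bonds and two stereocentres form in one catalytic, redox-neutral step from a commodity diol, and the minor enantiomer drains into the meso isomer. On this count it is more economical than any single step of the chosen route, which buys C13, C17 and C21 one epoxide at a time with stoichiometric magnesium.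
- **Against it:** A2 has two identical allyl ends, while the target needs the west end turned into the C7 carbinol (syn to C9) and the east end extended as plain methylenes toward C17. The ends would have to be told apart statistically or by extra steps. The unit covers two of eleven stereocentres and leaves the ring and the enoate open.
- **Comparison:** it is a fragment tactic. The chosen strategy settles the ring closure, the C2–C3 bond and the path to the Z-enoate in one disconnection, and every chain coupling is directional, so no desymmetrisation is needed.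

**Alternative 2:** The C24–C29 unit (and, read in reverse, C6–C11) is traced to the meso ketone A3, cis-3,5-bis(methoxymethoxy)cyclohexan-1-one, whose carbonyl-to-α-carbon bond is cut by oxygen insertion.
- **Key step:** a flavin-dependent Baeyer–Villiger monooxygenase with cofactor recycling inserts oxygen on one of the two enantiotopic sides of A3 and should give lactone A4, (4S,6R)-4,6-bis(methoxymethoxy)oxepan-2-one.
- **For it:** two stereocentres arise by desymmetrisation of an achiral ketone under mild conditions, and one lactone serves both syn pairs C7/C9 and C25/C27. The chosen route makes these pairs by two unrelated sequences (from 4 and from 18), so the alternative is the more unified plan here.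
- **Against it:** the enzyme's discrimination on a 3,5-dialkoxycyclohexanone would have to be found by screening. The lactone ends are a carboxyl and a CH2–O, whereas C6, C11 and C24 are methylenes and C29 is a carbinol, so each copy needs several redox and homologation steps. The methoxymethyl ethers must later be exchanged, and the ring is not addressed.
- **Comparison:** it supplies four of eleven stereocentres. The chosen strategy takes the same pairs from short known chemistry and puts the new chemistry where it replaces a ring closure and a separate olefination.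

**Alternative 3:** The disconnection is at C18–C19 and C19–C20, with C19 as a dithiane carbon between the west epoxide A6 (C5–C18) and the east epoxide A7 (C20–C40).
- **Key step:** lithiated 2-(tert-butyldimethylsilyl)-1,3-dithiane A5 opens A6 at C18, a polar additive triggers the 1,4-Brook shift of silicon to O17, and the new carbanion opens A7 at C20 to give the C5–C40 chain A8 in one flask.
- **For it:** it is the most convergent chain assembly considered: two large halves, two C–C bonds and one silyl ether in one operation. Its longest linear sequence is clearly shorter than that of the chosen route, in which four Grignard couplings follow one another on the growing C23–C40 piece.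
- **Against it:** C19 is a methylene, so the dithioketal must be removed reductively in the presence of two benzyl-type ethers and eight silyl ethers. The O17/O21 differentiation is not needed, since both oxygens end up alike. The union uses a strong alkyllithium base on two advanced fragments (A7 alone holds seven stereocentres). A8 stops at C5, so C3–C4, the C1–C2 unit, the ring and the enoate remain open.
- **Comparison:** it is stronger on convergence and weaker on what it leaves behind. The chosen route uses a dithiane only at C33, where the masked carbonyl becomes a carbinol, and closes the ring with the bond that completes the skeleton.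

Key step: step 32

## Remarks

- Remark on protection: O25 and O27 are carried as an isopropylidene acetal instead of two silyl ethers. The key-step precursor 48 and product 50 therefore bear seven TBS ethers and one acetonide.
- Assumption on the resolution: the (R,R) cobalt salen catalyst is taken to hydrate the (S)-enantiomer of a terminal alkyl epoxide faster, leaving (R)-2.
- Assumption on supply: tert-butyl 5-oxopentanoate 3, the racemic bromo epoxide 1 and the acetonide nitrile 18 are taken to be purchasable.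
- Abbreviations: TBS = tert-butyldimethylsilyl, PMB = 4-methoxybenzyl, Ipc = isopinocampheyl. Locants C1–C40 are those of the target.

## Route

Step 1
Reactants: 1 rac-2-(2-bromoethyl)oxirane
Product: 2 (R)-2-(2-bromoethyl)oxirane
Conditions: (R,R)-(salen)Co(OAc) (0.5 mol%; salen = N,N'-bis(3,5-di-tert-butylsalicylidene)cyclohexane-1,2-diamine dianion), H2O (0.55 equiv), THF, 0 °C to rt; distillation
Reagents that add atoms: none
Why: Jacobsen hydrolytic kinetic resolution of a terminal epoxide; the trivalent cobalt complex should hydrate the (S)-epoxide much faster, so the (R)-epoxide is recovered in high ee. The primary bromide is inert to water under these neutral conditions.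

Step 2
Reactants: 3 tert-butyl 5-oxopentanoate
Product: 4 tert-butyl (S)-5-hydroxyoct-7-enoate
Conditions: (+)-Ipc2BOMe, allylMgBr, Et2O, 0 °C to rt; then 3, −78 °C; NaOH, H2O2, 0 °C
Reagents that add atoms: allylmagnesium bromide, C=CC[Mg]Br
Why: Brown allylboration; the allylborane of the (−)-α-pinene series should deliver allyl to the Re face of the aldehyde through a chair transition state, which sets C7. The tert-butyl ester does not react with the borane at −78 °C.

Step 3
Reactants: 4 tert-butyl (S)-5-hydroxyoct-7-enoate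
Product: 5 tert-butyl (S)-5-[(tert-butoxycarbonyl)oxy]oct-7-enoate
Conditions: Boc2O, DMAP (cat.), MeCN, rt
Reagents that add atoms: di-tert-butyl dicarbonate, CC(C)(C)OC(=O)OC(=O)OC(C)(C)C
Why: DMAP-catalysed carbonate formation on a secondary alcohol; it installs the internal nucleophile for the next step.

Step 4
Reactants: 5 tert-butyl (S)-5-[(tert-butoxycarbonyl)oxy]oct-7-enoate
Product: 6 tert-butyl 4-[(4S,6S)-6-(iodomethyl)-2-oxo-1,3-dioxan-4-yl]butanoate
Conditions: IBr, toluene, −85 °C
Reagents that add atoms: iodine monobromide, IBr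
Why: iodocarbonate cyclisation of a homoallylic tert-butyl carbonate; the carbonyl oxygen opens the iodonium ion in a 6-exo mode through a chair with both substituents equatorial, which sets C9 syn to C7. Loss of the tert-butyl cation gives the cyclic carbonate.

Step 5
Reactants: 6 tert-butyl 4-[(4S,6S)-6-(iodomethyl)-2-oxo-1,3-dioxan-4-yl]butanoate
Product: 7 tert-butyl (5S)-5-hydroxy-6-[(2S)-oxiran-2-yl]hexanoate
Conditions: K2CO3, MeOH, rt
Reagents that add atoms: none
Why: methanolysis of the carbonate frees the C9 alkoxide, which displaces the neighbouring iodide (3-exo-tet) to the terminal epoxide; neither C–O bond at a stereocentre is broken.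

Step 6
Reactants: 7 tert-butyl (5S)-5-hydroxy-6-[(2S)-oxiran-2-yl]hexanoate
Product: 8 tert-butyl (5S)-5-[(tert-butyldimethylsilyl)oxy]-6-[(2S)-oxiran-2-yl]hexanoate
Conditions: TBSCl, imidazole, DMF, rt
Reagents that add atoms: tert-butyldimethylsilyl chloride, CC(C)(C)[Si](C)(C)Cl
Why: standard silylation of a secondary alcohol; the epoxide and the tert-butyl ester are stable.

Step 7
Reactants: 9 (E)-hept-2-en-1-ol
Product: 10 [(2R,3R)-3-butyloxiran-2-yl]methanol
Conditions: Ti(OiPr)4 (5 mol%), D-(−)-diisopropyl tartrate (6 mol%), t-BuOOH, 4 Å MS, CH2Cl2, −20 °C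
Reagents that add atoms: tert-butyl hydroperoxide, CC(C)(C)OO
Why: Sharpless asymmetric epoxidation of an (E)-allylic alcohol; the D-tartrate ligand directs oxygen to the face that gives the (2R,3R)-epoxy alcohol, which fixes C35 and prepares C36.

Step 8
Reactants: 10 [(2R,3R)-3-butyloxiran-2-yl]methanol
Product: 11 (2S,3S)-3-methylheptane-1,2-diol
Conditions: Me3Al (3 equiv), hexane/CH2Cl2, 0 °C to rt
Reagents that add atoms: trimethylaluminium, C[Al](C)C
Why: opening of a 2,3-epoxy alcohol by the aluminium alkoxide at C3 with inversion gives the 1,2-diol; this SN2 step sets C36 anti to the C35 oxygen.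

Step 9
Reactants: 11 (2S,3S)-3-methylheptane-1,2-diol
Product: 13 (2S)-2-[(2S)-hexan-2-yl]oxirane, via primary monotosylate 12 (not isolated)
Conditions: NaH (2.2 equiv), N-tosylimidazole, THF, 0 °C to rt
Reagents that add atoms: none
Why: one-pot sulfonylation of the primary alkoxide and 3-exo-tet closure by the secondary alkoxide; the C35–O bond is not broken, so the configuration is retained.

Step 10
Reactants: 14 1,3-dithiane; 13 (2S)-2-[(2S)-hexan-2-yl]oxirane
Product: 17 2-[(2R,3S)-2-[(4-methoxybenzyl)oxy]-3-methylheptyl]-1,3-dithiane, via 2-lithio-1,3-dithiane 15 (not isolated), via lithium alkoxide 16 (not isolated)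
Conditions: n-BuLi, THF, −30 °C; 13, −30 to 0 °C; then PMBBr, Bu4NI (cat.), DMPU, rt
Reagents that add atoms: 4-methoxybenzyl bromide, COc1ccc(CBr)cc1
Why: Corey–Seebach umpolung; the dithiane anion opens the epoxide at its CH2 terminus (C34). The lithium alkoxide is then benzylated in the same flask (Williamson), which marks O35 for the rest of the synthesis.

Step 11
Reactants: 18 tert-butyl 2-[(4R,6R)-6-(cyanomethyl)-2,2-dimethyl-1,3-dioxan-4-yl]acetate
Product: 19 2-[(4R,6S)-6-(2-hydroxyethyl)-2,2-dimethyl-1,3-dioxan-4-yl]acetonitrile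
Conditions: LiBH4, THF, MeOH (1 equiv), 0 °C to rt
Reagents that add atoms: none
Why: chemoselective borohydride reduction of an ester beside a nitrile; the acetonide is untouched.

Step 12
Reactants: 19 2-[(4R,6S)-6-(2-hydroxyethyl)-2,2-dimethyl-1,3-dioxan-4-yl]acetonitrile
Product: 20 2-[(4R,6R)-6-(2-chloroethyl)-2,2-dimethyl-1,3-dioxan-4-yl]acetonitrile
Conditions: PPh3, N-chlorosuccinimide, CH2Cl2, 0 °C to rt
Reagents that add atoms: N-chlorosuccinimide, O=C1CCC(=O)N1Cl
Why: Appel-type chlorination of a primary alcohol under neutral conditions; the chloride is the latent C23 nucleophile and should pass unchanged through steps 13–20.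

Step 13
Reactants: 20 2-[(4R,6R)-6-(2-chloroethyl)-2,2-dimethyl-1,3-dioxan-4-yl]acetonitrile
Product: 21 2-[(4S,6R)-6-(2-chloroethyl)-2,2-dimethyl-1,3-dioxan-4-yl]acetaldehyde
Conditions: i-Bu2AlH (1.2 equiv), CH2Cl2, −78 °C; aq. potassium sodium tartrate, then pH 5 acetate buffer
Reagents that add atoms: water, O
Why: partial reduction of the nitrile to the aluminium aldimine, which is hydrolysed to the aldehyde on work-up; the alkyl chloride and the acetonide are inert.

Step 14
Reactants: 21 2-[(4S,6R)-6-(2-chloroethyl)-2,2-dimethyl-1,3-dioxan-4-yl]acetaldehyde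
Product: 22 (2S)-1-[(4R,6R)-6-(2-chloroethyl)-2,2-dimethyl-1,3-dioxan-4-yl]pent-4-en-2-ol
Conditions: (−)-Ipc2BOMe, allylMgBr, Et2O, 0 °C to rt; then 21, −78 °C; NaOH, H2O2, 0 °C
Reagents that add atoms: allylmagnesium bromide, C=CC[Mg]Br
Why: Brown allylboration; the allylborane of the (+)-α-pinene series should add to the Si face and set C29 anti to O27. Reagent control is matched with the 1,3-anti preference of β-alkoxy aldehydes.

Step 15
Reactants: 22 (2S)-1-[(4R,6R)-6-(2-chloroethyl)-2,2-dimethyl-1,3-dioxan-4-yl]pent-4-en-2-ol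
Product: 23 C23–C32 alkene (23-chloro, 25,27-O-isopropylidene, 29-OTBS)
Conditions: TBSCl, imidazole, DMF, rt
Reagents that add atoms: tert-butyldimethylsilyl chloride, CC(C)(C)[Si](C)(C)Cl
Why: standard silylation of the homoallylic alcohol.

Step 16
Reactants: 23 C23–C32 alkene
Product: 25 C23–C32 iodide (23-chloro, 32-iodo, 25,27-O-isopropylidene, 29-OTBS), via C32 alkylzirconocene chloride 24 (not isolated)
Conditions: Cp2Zr(H)Cl, CH2Cl2, rt; then I2, 0 °C
Reagents that add atoms: iodine, [I][I]
Why: hydrozirconation places zirconium on the terminal carbon, and iodinolysis of the C–Zr bond gives the primary iodide in one flask. The alkyl chloride, silyl ether and acetonide do not react.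

Step 17
Reactants: 17 C33–C40 dithiane; 25 C23–C32 iodide
Product: 27 C23–C40 dithioketal (C33 as 1,3-dithiane, 35-OPMB, 29-OTBS, 25,27-O-isopropylidene, 23-chloro), via 2-lithio dithiane 26 (not isolated)
Conditions: 17 (1.2 equiv), t-BuLi, THF/HMPA (9:1), −78 °C; then 25, −78 to −40 °C
Reagents that add atoms: none
Why: alkylation of a lithiated 2-alkyl-1,3-dithiane with a primary iodide (Corey–Seebach) joins C32 to C33. The iodide should react far faster than the primary chloride, and O35 is 1,3 to the carbanion, so no β-elimination is open.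

Step 18
Reactants: 27 C23–C40 dithioketal
Product: 28 C23–C40 C33 ketone
Conditions: I2, NaHCO3, acetone/H2O, 0 °C
Reagents that add atoms: water, O
Why: oxidative hydrolysis of the dithioketal under buffered conditions; the PMB ether, silyl ether, acetonide and alkyl chloride are stable.

Step 19
Reactants: 28 C23–C40 C33 ketone
Product: 29 C23–C40 C33 alcohol (33-OH syn to 35-OPMB)
Conditions: LiAlH4, LiI, Et2O, −78 °C
Reagents that add atoms: none
Why: chelation-controlled 1,3-syn reduction of a β-alkoxy ketone; lithium bridges the ketone and the O35 benzyl-type ether in a six-membered chelate, and hydride adds anti to the C35 substituent. This sets C33 syn to C35.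

Step 20
Reactants: 29 C23–C40 C33 alcohol
Product: 30 C23–C40 chloride (29,33-bis-OTBS, 35-OPMB, 25,27-O-isopropylidene)
Conditions: TBSOTf, 2,6-lutidine, CH2Cl2, −78 °C
Reagents that add atoms: tert-butyldimethylsilyl triflate, CC(C)(C)[Si](C)(C)OS(=O)(=O)C(F)(F)F
Why: silylation of the secondary alcohol under buffered conditions that leave the acetonide and the PMB ether intact.

Step 21
Reactants: 30 C23–C40 chloride; 2 (R)-2-(2-bromoethyl)oxirane
Product: 32 C19–C40 bromo alcohol (19-bromo, 21-OH), via C23 Grignard reagent 31 (not isolated)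
Conditions: Mg (activated by BrCH2CH2Br), THF, 60 °C; then CuI (10 mol%), 2 (1.5 equiv), −40 to −20 °C
Reagents that add atoms: none
Why: copper-catalysed SN2 opening of a terminal epoxide at its CH2 terminus by a primary alkyl Grignard reagent forms C22–C23. C21 comes unchanged from 2, and at −40 °C the epoxide should be attacked much faster than a primary bromide.

Step 22
Reactants: 32 C19–C40 bromo alcohol
Product: 33 C19–C40 bromide (21-OTBS)
Conditions: TBSOTf, 2,6-lutidine, CH2Cl2, −78 °C
Reagents that add atoms: tert-butyldimethylsilyl triflate, CC(C)(C)[Si](C)(C)OS(=O)(=O)C(F)(F)F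
Why: silylation as in step 20; the primary bromide is inert.

Step 23
Reactants: 33 C19–C40 bromide; 2 (R)-2-(2-bromoethyl)oxirane
Product: 35 C15–C40 bromo alcohol (15-bromo, 17-OH), via C19 Grignard reagent 34 (not isolated)
Conditions: Mg, THF, rt; then CuI (10 mol%), 2 (1.5 equiv), −40 to −20 °C
Reagents that add atoms: none
Why: second cycle of the copper-catalysed Grignard–epoxide coupling, forming C18–C19; C17 is brought in by 2.

Step 24
Reactants: 35 C15–C40 bromo alcohol
Product: 36 C15–C40 bromide (17-OTBS)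
Conditions: TBSOTf, 2,6-lutidine, CH2Cl2, −78 °C
Reagents that add atoms: tert-butyldimethylsilyl triflate, CC(C)(C)[Si](C)(C)OS(=O)(=O)C(F)(F)F
Why: silylation as in step 20.

Step 25
Reactants: 36 C15–C40 bromide; 2 (R)-2-(2-bromoethyl)oxirane
Product: 38 C11–C40 bromo alcohol (11-bromo, 13-OH), via C15 Grignard reagent 37 (not isolated)
Conditions: Mg, THF, rt; then CuI (10 mol%), 2 (1.5 equiv), −40 to −20 °C
Reagents that add atoms: none
Why: third cycle, forming C14–C15; C13 is brought in by 2.

Step 26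
Reactants: 38 C11–C40 bromo alcohol
Product: 39 C11–C40 bromide (13-OTBS)
Conditions: TBSOTf, 2,6-lutidine, CH2Cl2, −78 °C
Reagents that add atoms: tert-butyldimethylsilyl triflate, CC(C)(C)[Si](C)(C)OS(=O)(=O)C(F)(F)F
Why: silylation as in step 20.

Step 27
Reactants: 39 C11–C40 bromide; 8 west epoxide (C3–C10)
Product: 41 C3–C40 hydroxy tert-butyl ester (9-OH), via C11 Grignard reagent 40 (not isolated)
Conditions: Mg, THF, rt; then CuI (10 mol%), 8 (1.3 equiv), −40 to −20 °C
Reagents that add atoms: none
Why: the same copper-catalysed epoxide opening forms C10–C11 and completes the chain. At −40 °C the hindered tert-butyl ester should not compete with the epoxide for the organocopper species.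

Step 28
Reactants: 41 C3–C40 hydroxy tert-butyl ester
Product: 43 C3–C40 carboxylic acid (9-OTBS), via C3 silyl ester 42 (not isolated)
Conditions: TBSOTf (4 equiv), 2,6-lutidine (6 equiv), CH2Cl2, 0 °C to rt; then K2CO3, MeOH/THF/H2O, rt; pH 4 work-up
Reagents that add atoms: tert-butyldimethylsilyl triflate, CC(C)(C)[Si](C)(C)OS(=O)(=O)C(F)(F)F
Why: the silyl triflate silylates O9 and also converts the tert-butyl ester into the silyl ester with loss of isobutene. The labile silyl ester is then hydrolysed under mild base, which leaves the secondary silyl ethers in place.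

Step 29
Reactants: 43 C3–C40 carboxylic acid; 44 thiophenol
Product: 45 C3–C40 S-phenyl thioester (35-OPMB)
Conditions: DCC, DMAP (cat.), CH2Cl2, 0 °C to rt
Reagents that add atoms: none
Why: Steglich-type thioesterification; the O-acylisourea is intercepted by the thiol, and every hydroxyl is protected.

Step 30
Reactants: 45 C3–C40 S-phenyl thioester
Product: 46 C3–C40 thioester with free 35-OH
Conditions: DDQ, CH2Cl2/aq. NaH2PO4–Na2HPO4 buffer (pH 7), 0 °C
Reagents that add atoms: none
Why: oxidative cleavage of the PMB ether by hydride abstraction and hydrolysis; silyl ethers, the acetonide and the aryl thioester are not oxidised.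

Step 31
Reactants: 46 C3–C40 thioester with free 35-OH; 47 2,2-dimethyl-1,3-dioxane-4,6-dione
Product: 48 seco malonic half-ester (O35–CO–CH2–CO2H, C3 S-phenyl thioester)
Conditions: toluene, 90 °C
Reagents that add atoms: none
Why: thermal alcoholysis of the dioxanedione gives the malonic acid monoester and acetone without any coupling agent. The thioester is not an acyl donor toward a hindered alcohol at this temperature.

Step 32
Reactants: 48 seco malonic half-ester
Product: 50 36-membered 3-oxo lactone (C3 ketone, C2 methylene), via macrocyclic 2-carboxy-3-oxo lactone 49 (not isolated)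
Conditions: MgBr2·OEt2 (5 equiv), Et3N (10 equiv), imidazole (2 equiv), THF; 48 added by syringe pump to 0.5 mM, rt to 40 °C
Reagents that add atoms: none
Why: Proposed new method: MgBr2·OEt2 and Et3N should turn the malonic half-ester into a chelated magnesium carboxylate–enolate whose α-carbon (C2) adds to the thioester carbonyl (C3); collapse of the tetrahedral intermediate expels thiophenolate to give the C-acylated malonate 49, which decarboxylates through its magnesium β-keto carboxylate and so cannot revert. The closest known reaction type is the intermolecular magnesium-mediated decarboxylative Claisen condensation of malonic half-esters with acyl imidazoles or thioesters, here run within one molecule. The 36-membered ring closes by an end-to-end intramolecular acyl substitution (exo-trig at C3), which has no entropic help other than dilution and slow addition. No stereocentre is created: C2 ends as a methylene and the eleven existing centres lie outside the reacting atoms. The step needs chemoselectivity for intramolecular C-acylation over plain decarboxylation to the O35 acetate, over enolisation of the thioester and over oligomerisation. The bidentate magnesium malonate is by far the most acidic and most nucleophilic carbon site, the aryl thioester is the only activated acyl group, and the β-keto ester product is held as its magnesium chelate and thereby protected from further acylation. Imidazole is intended as ligand and proton shuttle at magnesium.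

Step 33
Reactants: 50 36-membered 3-oxo lactone
Product: 51 (E)-enol triflate (C3–OTf trans to C1)
Conditions: Tf2O, aq. Me4NOH, toluene, 0 °C
Reagents that add atoms: triflic anhydride, O=S(=O)(OS(=O)(=O)C(F)(F)F)C(F)(F)F
Why: O-sulfonylation of a β-keto ester enolate. With the non-coordinating tetramethylammonium counter-ion the enolate is not chelated and adopts the dipole-minimised geometry with the enolate oxygen anti to the ester carbonyl, which should give the (E)-triflate.

Step 34
Reactants: 51 (E)-enol triflate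
Product: 52 protected (Z)-enoate macrolactone
Conditions: MeMgBr, Fe(acac)3 (10 mol%), THF/NMP, −30 °C
Reagents that add atoms: methylmagnesium bromide, C[Mg]Br
Why: iron-catalysed Kumada-type coupling of an enol triflate with a methyl Grignard reagent proceeds with retention of alkene geometry, so methyl takes the place trans to C1 and the enoate is Z. The coupling should be much faster than Grignard addition to the lactone at −30 °C.

Step 35
Reactants: 52 protected (Z)-enoate macrolactone
Product: 53 CNP0126363.4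
Conditions: aq. HF (48%), MeCN/THF, 0 °C to rt
Reagents that add atoms: none
Why: acidic fluoride cleaves the seven TBS ethers and hydrolyses the acetonide in one operation. The conditions are non-basic, so the Z-enoate should not isomerise and the lactone should not migrate.

## Compound list

1 | rac-2-(2-bromoethyl)oxirane | BrCCC1CO1 | starting material
2 | (R)-2-(2-bromoethyl)oxirane | BrCC[C@@H]1CO1 | intermediate
3 | tert-butyl 5-oxopentanoate | O=CCCCC(=O)OC(C)(C)C | starting material
4 | tert-butyl (S)-5-hydroxyoct-7-enoate | C=CC[C@@H](O)CCCC(=O)OC(C)(C)C | intermediate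
5 | tert-butyl (S)-5-[(tert-butoxycarbonyl)oxy]oct-7-enoate | C=CC[C@@H](OC(=O)OC(C)(C)C)CCCC(=O)OC(C)(C)C | intermediate
6 | tert-butyl 4-[(4S,6S)-6-(iodomethyl)-2-oxo-1,3-dioxan-4-yl]butanoate (cis carbonate) | IC[C@@H]1C[C@H](CCCC(=O)OC(C)(C)C)OC(=O)O1 | intermediate
7 | tert-butyl (5S)-5-hydroxy-6-[(2S)-oxiran-2-yl]hexanoate | C1O[C@H]1C[C@@H](O)CCCC(=O)OC(C)(C)C | intermediate
8 | tert-butyl (5S)-5-[(tert-butyldimethylsilyl)oxy]-6-[(2S)-oxiran-2-yl]hexanoate (west epoxide, C3–C10) | C1O[C@H]1C[C@@H](O[Si](C)(C)C(C)(C)C)CCCC(=O)OC(C)(C)C | intermediate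
9 | (E)-hept-2-en-1-ol | CCCC/C=C/CO | starting material
10 | [(2R,3R)-3-butyloxiran-2-yl]methanol | CCCC[C@H]1O[C@@H]1CO | intermediate
11 | (2S,3S)-3-methylheptane-1,2-diol | CCCC[C@H](C)[C@H](O)CO | intermediate
12 | (2S,3S)-2-hydroxy-3-methylheptyl 4-methylbenzenesulfonate | CCCC[C@H](C)[C@H](O)COS(=O)(=O)c1ccc(C)cc1 | intermediate
13 | (2S)-2-[(2S)-hexan-2-yl]oxirane (C34–C40) | CCCC[C@H](C)[C@H]1CO1 | intermediate
14 | 1,3-dithiane | C1CSCSC1 | starting material
15 | 2-lithio-1,3-dithiane | [Li]C1SCCCS1 | intermediate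
16 | lithium (2R,3S)-1-(1,3-dithian-2-yl)-3-methylheptan-2-olate | CCCC[C@H](C)[C@H](O[Li])CC1SCCCS1 | intermediate
17 | 2-[(2R,3S)-2-[(4-methoxybenzyl)oxy]-3-methylheptyl]-1,3-dithiane (C33–C40) | CCCC[C@H](C)[C@H](OCc1ccc(OC)cc1)CC1SCCCS1 | intermediate
18 | tert-butyl 2-[(4R,6R)-6-(cyanomethyl)-2,2-dimethyl-1,3-dioxan-4-yl]acetate (C23–C29) | N#CC[C@@H]1C[C@@H](OC(C)(C)O1)CC(=O)OC(C)(C)C | starting material
19 | 2-[(4R,6S)-6-(2-hydroxyethyl)-2,2-dimethyl-1,3-dioxan-4-yl]acetonitrile | N#CC[C@@H]1C[C@@H](OC(C)(C)O1)CCO | intermediate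
20 | 2-[(4R,6R)-6-(2-chloroethyl)-2,2-dimethyl-1,3-dioxan-4-yl]acetonitrile | N#CC[C@@H]1C[C@@H](OC(C)(C)O1)CCCl | intermediate
21 | 2-[(4S,6R)-6-(2-chloroethyl)-2,2-dimethyl-1,3-dioxan-4-yl]acetaldehyde | O=CC[C@@H]1C[C@@H](OC(C)(C)O1)CCCl | intermediate
22 | (2S)-1-[(4R,6R)-6-(2-chloroethyl)-2,2-dimethyl-1,3-dioxan-4-yl]pent-4-en-2-ol | C=CC[C@H](O)C[C@@H]1C[C@@H](OC(C)(C)O1)CCCl | intermediate
23 | TBS ether of 22 (C23–C32 alkene; 23-chloro, 25,27-O-isopropylidene, 29-OTBS) | C=CC[C@H](O[Si](C)(C)C(C)(C)C)C[C@@H]1C[C@@H](OC(C)(C)O1)CCCl | intermediate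
24 | C32 alkyl(chloro)bis(cyclopentadienyl)zirconium from 23 | Cl[Zr](C1C=CC=C1)(C1C=CC=C1)CCC[C@H](O[Si](C)(C)C(C)(C)C)C[C@@H]1C[C@@H](OC(C)(C)O1)CCCl | intermediate
25 | C23–C32 iodide (32-iodo, 23-chloro, 25,27-O-isopropylidene, 29-OTBS) | ICCC[C@H](O[Si](C)(C)C(C)(C)C)C[C@@H]1C[C@@H](OC(C)(C)O1)CCCl | intermediate
26 | 2-lithio derivative of 17 | CCCC[C@H](C)[C@H](OCc1ccc(OC)cc1)CC1([Li])SCCCS1 | intermediate
27 | C23–C40 dithioketal (C33 as 1,3-dithiane-2,2-diyl, 35-OPMB, 29-OTBS, 25,27-O-isopropylidene, 23-chloro) | CCCC[C@H](C)[C@H](OCc1ccc(OC)cc1)CC1(SCCCS1)CCC[C@H](O[Si](C)(C)C(C)(C)C)C[C@@H]2C[C@@H](OC(C)(C)O2)CCCl | intermediate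
28 | C23–C40 C33 ketone | CCCC[C@H](C)[C@H](OCc1ccc(OC)cc1)CC(=O)CCC[C@H](O[Si](C)(C)C(C)(C)C)C[C@@H]2C[C@@H](OC(C)(C)O2)CCCl | intermediate
29 | C23–C40 C33 alcohol (33-OH syn to 35-OPMB) | CCCC[C@H](C)[C@H](OCc1ccc(OC)cc1)C[C@H](O)CCC[C@H](O[Si](C)(C)C(C)(C)C)C[C@@H]2C[C@@H](OC(C)(C)O2)CCCl | intermediate
30 | C23–C40 chloride (29,33-bis-OTBS, 35-OPMB, 25,27-O-isopropylidene) | CCCC[C@H](C)[C@H](OCc1ccc(OC)cc1)C[C@H](O[Si](C)(C)C(C)(C)C)CCC[C@H](O[Si](C)(C)C(C)(C)C)C[C@@H]2C[C@@H](OC(C)(C)O2)CCCl | intermediate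
31 | C23 Grignard reagent from 30 | CCCC[C@H](C)[C@H](OCc1ccc(OC)cc1)C[C@H](O[Si](C)(C)C(C)(C)C)CCC[C@H](O[Si](C)(C)C(C)(C)C)C[C@@H]2C[C@@H](OC(C)(C)O2)CC[Mg]Cl | intermediate
32 | C19–C40 bromo alcohol (19-bromo, 21-OH) | CCCC[C@H](C)[C@H](OCc1ccc(OC)cc1)C[C@H](O[Si](C)(C)C(C)(C)C)CCC[C@H](O[Si](C)(C)C(C)(C)C)C[C@@H]2C[C@@H](OC(C)(C)O2)CCC[C@H](O)CCBr | intermediate
33 | C19–C40 bromide (21-OTBS) | CCCC[C@H](C)[C@H](OCc1ccc(OC)cc1)C[C@H](O[Si](C)(C)C(C)(C)C)CCC[C@H](O[Si](C)(C)C(C)(C)C)C[C@@H]2C[C@@H](OC(C)(C)O2)CCC[C@H](O[Si](C)(C)C(C)(C)C)CCBr | intermediate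
34 | C19 Grignard reagent from 33 | CCCC[C@H](C)[C@H](OCc1ccc(OC)cc1)C[C@H](O[Si](C)(C)C(C)(C)C)CCC[C@H](O[Si](C)(C)C(C)(C)C)C[C@@H]2C[C@@H](OC(C)(C)O2)CCC[C@H](O[Si](C)(C)C(C)(C)C)CC[Mg]Br | intermediate
35 | C15–C40 bromo alcohol (15-bromo, 17-OH) | CCCC[C@H](C)[C@H](OCc1ccc(OC)cc1)C[C@H](O[Si](C)(C)C(C)(C)C)CCC[C@H](O[Si](C)(C)C(C)(C)C)C[C@@H]2C[C@@H](OC(C)(C)O2)CCC[C@H](O[Si](C)(C)C(C)(C)C)CCC[C@H](O)CCBr | intermediate
36 | C15–C40 bromide (17-OTBS) | CCCC[C@H](C)[C@H](OCc1ccc(OC)cc1)C[C@H](O[Si](C)(C)C(C)(C)C)CCC[C@H](O[Si](C)(C)C(C)(C)C)C[C@@H]2C[C@@H](OC(C)(C)O2)CCC[C@H](O[Si](C)(C)C(C)(C)C)CCC[C@H](O[Si](C)(C)C(C)(C)C)CCBr | intermediate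
37 | C15 Grignard reagent from 36 | CCCC[C@H](C)[C@H](OCc1ccc(OC)cc1)C[C@H](O[Si](C)(C)C(C)(C)C)CCC[C@H](O[Si](C)(C)C(C)(C)C)C[C@@H]2C[C@@H](OC(C)(C)O2)CCC[C@H](O[Si](C)(C)C(C)(C)C)CCC[C@H](O[Si](C)(C)C(C)(C)C)CC[Mg]Br | intermediate
38 | C11–C40 bromo alcohol (11-bromo, 13-OH) | CCCC[C@H](C)[C@H](OCc1ccc(OC)cc1)C[C@H](O[Si](C)(C)C(C)(C)C)CCC[C@H](O[Si](C)(C)C(C)(C)C)C[C@@H]2C[C@@H](OC(C)(C)O2)CCC[C@H](O[Si](C)(C)C(C)(C)C)CCC[C@H](O[Si](C)(C)C(C)(C)C)CCC[C@H](O)CCBr | intermediate
39 | C11–C40 bromide (13-OTBS) | CCCC[C@H](C)[C@H](OCc1ccc(OC)cc1)C[C@H](O[Si](C)(C)C(C)(C)C)CCC[C@H](O[Si](C)(C)C(C)(C)C)C[C@@H]2C[C@@H](OC(C)(C)O2)CCC[C@H](O[Si](C)(C)C(C)(C)C)CCC[C@H](O[Si](C)(C)C(C)(C)C)CCC[C@H](O[Si](C)(C)C(C)(C)C)CCBr | intermediate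
40 | C11 Grignard reagent from 39 | CCCC[C@H](C)[C@H](OCc1ccc(OC)cc1)C[C@H](O[Si](C)(C)C(C)(C)C)CCC[C@H](O[Si](C)(C)C(C)(C)C)C[C@@H]2C[C@@H](OC(C)(C)O2)CCC[C@H](O[Si](C)(C)C(C)(C)C)CCC[C@H](O[Si](C)(C)C(C)(C)C)CCC[C@H](O[Si](C)(C)C(C)(C)C)CC[Mg]Br | intermediate
41 | C3–C40 hydroxy tert-butyl ester (9-OH; 7,13,17,21,29,33-OTBS; 25,27-O-isopropylidene; 35-OPMB) | CCCC[C@H](C)[C@H](OCc1ccc(OC)cc1)C[C@H](O[Si](C)(C)C(C)(C)C)CCC[C@H](O[Si](C)(C)C(C)(C)C)C[C@@H]2C[C@@H](OC(C)(C)O2)CCC[C@H](O[Si](C)(C)C(C)(C)C)CCC[C@H](O[Si](C)(C)C(C)(C)C)CCC[C@H](O[Si](C)(C)C(C)(C)C)CCC[C@@H](O)C[C@@H](O[Si](C)(C)C(C)(C)C)CCCC(=O)OC(C)(C)C | intermediate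
42 | C3 tert-butyldimethylsilyl ester of 43 | CCCC[C@H](C)[C@H](OCc1ccc(OC)cc1)C[C@H](O[Si](C)(C)C(C)(C)C)CCC[C@H](O[Si](C)(C)C(C)(C)C)C[C@@H]2C[C@@H](OC(C)(C)O2)CCC[C@H](O[Si](C)(C)C(C)(C)C)CCC[C@H](O[Si](C)(C)C(C)(C)C)CCC[C@H](O[Si](C)(C)C(C)(C)C)CCC[C@@H](O[Si](C)(C)C(C)(C)C)C[C@@H](O[Si](C)(C)C(C)(C)C)CCCC(=O)O[Si](C)(C)C(C)(C)C | intermediate
43 | C3–C40 carboxylic acid (seven OTBS, 25,27-O-isopropylidene, 35-OPMB) | CCCC[C@H](C)[C@H](OCc1ccc(OC)cc1)C[C@H](O[Si](C)(C)C(C)(C)C)CCC[C@H](O[Si](C)(C)C(C)(C)C)C[C@@H]2C[C@@H](OC(C)(C)O2)CCC[C@H](O[Si](C)(C)C(C)(C)C)CCC[C@H](O[Si](C)(C)C(C)(C)C)CCC[C@H](O[Si](C)(C)C(C)(C)C)CCC[C@@H](O[Si](C)(C)C(C)(C)C)C[C@@H](O[Si](C)(C)C(C)(C)C)CCCC(=O)O | intermediate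
44 | thiophenol | Sc1ccccc1 | starting material
45 | C3–C40 S-phenyl thioester (35-OPMB) | CCCC[C@H](C)[C@H](OCc1ccc(OC)cc1)C[C@H](O[Si](C)(C)C(C)(C)C)CCC[C@H](O[Si](C)(C)C(C)(C)C)C[C@@H]2C[C@@H](OC(C)(C)O2)CCC[C@H](O[Si](C)(C)C(C)(C)C)CCC[C@H](O[Si](C)(C)C(C)(C)C)CCC[C@H](O[Si](C)(C)C(C)(C)C)CCC[C@@H](O[Si](C)(C)C(C)(C)C)C[C@@H](O[Si](C)(C)C(C)(C)C)CCCC(=O)Sc1ccccc1 | intermediate
46 | C3–C40 S-phenyl thioester with free 35-OH | CCCC[C@H](C)[C@H](O)C[C@H](O[Si](C)(C)C(C)(C)C)CCC[C@H](O[Si](C)(C)C(C)(C)C)C[C@@H]2C[C@@H](OC(C)(C)O2)CCC[C@H](O[Si](C)(C)C(C)(C)C)CCC[C@H](O[Si](C)(C)C(C)(C)C)CCC[C@H](O[Si](C)(C)C(C)(C)C)CCC[C@@H](O[Si](C)(C)C(C)(C)C)C[C@@H](O[Si](C)(C)C(C)(C)C)CCCC(=O)Sc1ccccc1 | intermediate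
47 | 2,2-dimethyl-1,3-dioxane-4,6-dione | CC1(C)OC(=O)CC(=O)O1 | starting material
48 | seco malonic half-ester (O35 hydrogen malonate, C3 S-phenyl thioester; key-step precursor) | CCCC[C@H](C)[C@H](OC(=O)CC(=O)O)C[C@H](O[Si](C)(C)C(C)(C)C)CCC[C@H](O[Si](C)(C)C(C)(C)C)C[C@@H]2C[C@@H](OC(C)(C)O2)CCC[C@H](O[Si](C)(C)C(C)(C)C)CCC[C@H](O[Si](C)(C)C(C)(C)C)CCC[C@H](O[Si](C)(C)C(C)(C)C)CCC[C@@H](O[Si](C)(C)C(C)(C)C)C[C@@H](O[Si](C)(C)C(C)(C)C)CCCC(=O)Sc1ccccc1 | intermediate
49 | macrocyclic 2-carboxy-3-oxo lactone (C-acylated malonate) | CCCC[C@H](C)[C@H]1C[C@H](O[Si](C)(C)C(C)(C)C)CCC[C@H](O[Si](C)(C)C(C)(C)C)C[C@@H]2C[C@@H](OC(C)(C)O2)CCC[C@H](O[Si](C)(C)C(C)(C)C)CCC[C@H](O[Si](C)(C)C(C)(C)C)CCC[C@H](O[Si](C)(C)C(C)(C)C)CCC[C@@H](O[Si](C)(C)C(C)(C)C)C[C@@H](O[Si](C)(C)C(C)(C)C)CCCC(=O)C(C(=O)O)C(=O)O1 | intermediate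
50 | 36-membered 3-oxo lactone (key-step product) | CCCC[C@H](C)[C@H]1C[C@H](O[Si](C)(C)C(C)(C)C)CCC[C@H](O[Si](C)(C)C(C)(C)C)C[C@@H]2C[C@@H](OC(C)(C)O2)CCC[C@H](O[Si](C)(C)C(C)(C)C)CCC[C@H](O[Si](C)(C)C(C)(C)C)CCC[C@H](O[Si](C)(C)C(C)(C)C)CCC[C@@H](O[Si](C)(C)C(C)(C)C)C[C@@H](O[Si](C)(C)C(C)(C)C)CCCC(=O)CC(=O)O1 | intermediate
51 | (E)-enol triflate of 50 (C3–OTf trans to C1) | CCCC[C@H](C)[C@H]1C[C@H](O[Si](C)(C)C(C)(C)C)CCC[C@H](O[Si](C)(C)C(C)(C)C)C[C@@H]2C[C@@H](OC(C)(C)O2)CCC[C@H](O[Si](C)(C)C(C)(C)C)CCC[C@H](O[Si](C)(C)C(C)(C)C)CCC[C@H](O[Si](C)(C)C(C)(C)C)CCC[C@@H](O[Si](C)(C)C(C)(C)C)C[C@@H](O[Si](C)(C)C(C)(C)C)CCC/C(OS(=O)(=O)C(F)(F)F)=C\C(=O)O1 | intermediate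
52 | protected (Z)-3-methyl enoate macrolactone (seven OTBS, 25,27-O-isopropylidene) | CCCC[C@H](C)[C@H]1C[C@H](O[Si](C)(C)C(C)(C)C)CCC[C@H](O[Si](C)(C)C(C)(C)C)C[C@@H]2C[C@@H](OC(C)(C)O2)CCC[C@H](O[Si](C)(C)C(C)(C)C)CCC[C@H](O[Si](C)(C)C(C)(C)C)CCC[C@H](O[Si](C)(C)C(C)(C)C)CCC[C@@H](O[Si](C)(C)C(C)(C)C)C[C@@H](O[Si](C)(C)C(C)(C)C)CCC/C(C)=C\C(=O)O1 | intermediate
53 | CNP0126363.4 | CCCC[C@H](C)[C@H]1C[C@H](O)CCC[C@H](O)C[C@@H](O)C[C@@H](O)CCC[C@H](O)CCC[C@H](O)CCC[C@H](O)CCC[C@@H](O)C[C@@H](O)CCC/C(C)=C\C(=O)O1 | target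

## Step count and risks

Total step count: 35. Longest linear sequence: 25 steps (from 18 through steps 11–35).

**Step 32 (key step, proposed new method).** The most likely failure is that the magnesium malonate decarboxylates to the O35 acetate before it meets the remote thioester, or that acylation occurs between molecules and gives dimers and oligomers, because a 36-membered closure has no entropic help beyond dilution. The fallback uses known chemistry and sets out from acid 43. Condensation with 47 (DCC, DMAP) would give the acyl Meldrum's acid F1. DDQ would free O35 to give the hydroxy acyl Meldrum's acid F2. Thermolysis of F2 in refluxing toluene at high dilution would release the acylketene, which the C35 hydroxyl traps as the same β-keto lactone, so the route is rejoined at 50.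

**Step 21 (and its repeats, steps 23, 25 and 27).** Magnesium insertion into the primary chloride may be sluggish and accompanied by Wurtz-type homocoupling. Chemoselectivity is lost if the copper-catalysed substitution also attacks the primary bromide of 2 or of the product. The fallback sets out from 30: NaI in acetone would give the primary iodide F3. Iodine–lithium exchange (t-BuLi, Et2O, −78 °C) and BF3·OEt2-promoted opening of 2 at −78 °C, where a primary bromide is inert, would return to 32.

**Step 19.** Facial selectivity may be poor if the lithium chelate between the C33 ketone and the O35 ether is loose, which would give the anti isomer at C33. The fallback sets out from 28: DDQ would remove the PMB group to give the β-hydroxy ketone F4. Narasaka–Prasad reduction (Et2BOMe, NaBH4, THF/MeOH, −78 °C) would give the syn-diol F5 through the boron chelate. 4-Methoxybenzaldehyde dimethyl acetal with an acid catalyst would give the cis 4-methoxybenzylidene acetal F6. i-Bu2AlH, which coordinates the less hindered O33, would open it to the O35 PMB ether with free 33-OH, which is 29.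

**Step 28.** The acetonide or the PMB ether may be lost under the excess silyl triflate needed to cleave the tert-butyl ester. The fallback sets out from 41: silylation with one equivalent of TBSOTf at −78 °C would give the fully silylated tert-butyl ester F7. i-Bu2AlH would reduce it to the C3 primary alcohol F8. Oxidation with TEMPO and PhI(OAc)2 in aqueous MeCN would give acid 43.

**Step 33.** Enol triflate geometry may erode through enolate equilibration, or aqueous hydroxide may hydrolyse the lactone. The fallback sets out from 50: (EtO)2P(O)Cl with Et3N and DMAP in HMPA would give the (E)-enol diethyl phosphate F9 under non-chelating conditions. Me2CuLi would then replace the phosphate by methyl with retention through addition–elimination and give 52.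

## Further compounds

F1 | step 32 | acyl Meldrum's acid of 43 (enol form, 35-OPMB) | CCCC[C@H](C)[C@H](OCc1ccc(OC)cc1)C[C@H](O[Si](C)(C)C(C)(C)C)CCC[C@H](O[Si](C)(C)C(C)(C)C)C[C@@H]2C[C@@H](OC(C)(C)O2)CCC[C@H](O[Si](C)(C)C(C)(C)C)CCC[C@H](O[Si](C)(C)C(C)(C)C)CCC[C@H](O[Si](C)(C)C(C)(C)C)CCC[C@@H](O[Si](C)(C)C(C)(C)C)C[C@@H](O[Si](C)(C)C(C)(C)C)CCCC(O)=C1C(=O)OC(C)(C)OC1=O
F2 | step 32 | hydroxy acyl Meldrum's acid (free 35-OH) | CCCC[C@H](C)[C@H](O)C[C@H](O[Si](C)(C)C(C)(C)C)CCC[C@H](O[Si](C)(C)C(C)(C)C)C[C@@H]2C[C@@H](OC(C)(C)O2)CCC[C@H](O[Si](C)(C)C(C)(C)C)CCC[C@H](O[Si](C)(C)C(C)(C)C)CCC[C@H](O[Si](C)(C)C(C)(C)C)CCC[C@@H](O[Si](C)(C)C(C)(C)C)C[C@@H](O[Si](C)(C)C(C)(C)C)CCCC(O)=C1C(=O)OC(C)(C)OC1=O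
F3 | step 21 | C23–C40 primary iodide | CCCC[C@H](C)[C@H](OCc1ccc(OC)cc1)C[C@H](O[Si](C)(C)C(C)(C)C)CCC[C@H](O[Si](C)(C)C(C)(C)C)C[C@@H]2C[C@@H](OC(C)(C)O2)CCI
F4 | step 19 | C23–C40 β-hydroxy ketone (35-OH, C33 ketone) | CCCC[C@H](C)[C@H](O)CC(=O)CCC[C@H](O[Si](C)(C)C(C)(C)C)C[C@@H]2C[C@@H](OC(C)(C)O2)CCCl
F5 | step 19 | C23–C40 syn-33,35-diol | CCCC[C@H](C)[C@H](O)C[C@H](O)CCC[C@H](O[Si](C)(C)C(C)(C)C)C[C@@H]2C[C@@H](OC(C)(C)O2)CCCl
F6 | step 19 | cis 33,35-O-(4-methoxybenzylidene) acetal | CCCC[C@H](C)[C@H]3C[C@@H](CCC[C@H](O[Si](C)(C)C(C)(C)C)C[C@@H]2C[C@@H](OC(C)(C)O2)CCCl)O[C@@H](c4ccc(OC)cc4)O3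
F7 | step 28 | C3–C40 tert-butyl ester with 9-OTBS | CCCC[C@H](C)[C@H](OCc1ccc(OC)cc1)C[C@H](O[Si](C)(C)C(C)(C)C)CCC[C@H](O[Si](C)(C)C(C)(C)C)C[C@@H]2C[C@@H](OC(C)(C)O2)CCC[C@H](O[Si](C)(C)C(C)(C)C)CCC[C@H](O[Si](C)(C)C(C)(C)C)CCC[C@H](O[Si](C)(C)C(C)(C)C)CCC[C@@H](O[Si](C)(C)C(C)(C)C)C[C@@H](O[Si](C)(C)C(C)(C)C)CCCC(=O)OC(C)(C)C
F8 | step 28 | C3 primary alcohol | CCCC[C@H](C)[C@H](OCc1ccc(OC)cc1)C[C@H](O[Si](C)(C)C(C)(C)C)CCC[C@H](O[Si](C)(C)C(C)(C)C)C[C@@H]2C[C@@H](OC(C)(C)O2)CCC[C@H](O[Si](C)(C)C(C)(C)C)CCC[C@H](O[Si](C)(C)C(C)(C)C)CCC[C@H](O[Si](C)(C)C(C)(C)C)CCC[C@@H](O[Si](C)(C)C(C)(C)C)C[C@@H](O[Si](C)(C)C(C)(C)C)CCCCO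
F9 | step 33 | (E)-enol diethyl phosphate of 50 | CCCC[C@H](C)[C@H]1C[C@H](O[Si](C)(C)C(C)(C)C)CCC[C@H](O[Si](C)(C)C(C)(C)C)C[C@@H]2C[C@@H](OC(C)(C)O2)CCC[C@H](O[Si](C)(C)C(C)(C)C)CCC[C@H](O[Si](C)(C)C(C)(C)C)CCC[C@H](O[Si](C)(C)C(C)(C)C)CCC[C@@H](O[Si](C)(C)C(C)(C)C)C[C@@H](O[Si](C)(C)C(C)(C)C)CCC/C(OP(=O)(OCC)OCC)=C\C(=O)O1
A1 | alternative 1 | pentane-1,5-diol | OCCCCCO
A2 | alternative 1 | (4R,8R)-undeca-1,10-diene-4,8-diol | C=CC[C@H](O)CCC[C@@H](O)CC=C
A3 | alternative 2 | cis-3,5-bis(methoxymethoxy)cyclohexan-1-one (meso) | O=C1C[C@@H](OCOC)C[C@@H](OCOC)C1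
A4 | alternative 2 | (4S,6R)-4,6-bis(methoxymethoxy)oxepan-2-one | O=C1C[C@@H](OCOC)C[C@@H](OCOC)CO1
A5 | alternative 3 | 2-(tert-butyldimethylsilyl)-1,3-dithiane | CC(C)(C)[Si](C)(C)C1SCCCS1
A6 | alternative 3 | west epoxide (C5–C18; 17,18-epoxide, 7,9,13-tris-OTBS, 5-OPMB) | C1O[C@@H]1CCC[C@H](O[Si](C)(C)C(C)(C)C)CCC[C@@H](O[Si](C)(C)C(C)(C)C)C[C@@H](O[Si](C)(C)C(C)(C)C)CCOCc1ccc(OC)cc1
A7 | alternative 3 | east epoxide (C20–C40; 20,21-epoxide, 25,27,29,33-tetrakis-OTBS, 35-OPMB) | CCCC[C@H](C)[C@H](OCc1ccc(OC)cc1)C[C@H](O[Si](C)(C)C(C)(C)C)CCC[C@H](O[Si](C)(C)C(C)(C)C)C[C@@H](O[Si](C)(C)C(C)(C)C)C[C@@H](O[Si](C)(C)C(C)(C)C)CCC[C@H]1CO1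
A8 | alternative 3 | C5–C40 chain with C19 dithiane, 17-OTBS and free 21-OH | CCCC[C@H](C)[C@H](OCc1ccc(OC)cc1)C[C@H](O[Si](C)(C)C(C)(C)C)CCC[C@H](O[Si](C)(C)C(C)(C)C)C[C@@H](O[Si](C)(C)C(C)(C)C)C[C@@H](O[Si](C)(C)C(C)(C)C)CCC[C@H](O)CC1(SCCCS1)C[C@H](O[Si](C)(C)C(C)(C)C)CCC[C@H](O[Si](C)(C)C(C)(C)C)CCC[C@@H](O[Si](C)(C)C(C)(C)C)C[C@@H](O[Si](C)(C)C(C)(C)C)CCOCc1ccc(OC)cc1
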